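## Retrosynthetic overview

1. Target 17 ⇒ 14 + 15: the C8–CH2 bond is cut last (Friedel–Crafts with the o-quinone methide of 15; C8 is the only free A-ring carbon). 14 ⇒ 12 ⇒ 11 by chelation-directed 5-O-demethylation and 6-O-methylation.
2. 11 ⇒ 9: the pyranone ring (O1, C2, C3, C4, C4a, C8a) is traced back to the five-membered furan-3(2H)-one ring (O1, C2, C3, C4, C8a) of a spirodienone. A 1,2-shift of the C4 acyl group from C8a to C4a enlarges the ring and rearomatises ring A.
3. Enabling feature: in ring A the ether oxygen O1 on C8a is para to the oxygen on C6, and the C4 carbonyl sits on the neighbouring C4a. Ring A plus O1 and C4 is therefore a disguised 4-alkoxy-4-acyl-2,6-dimethoxycyclohexa-2,5-dienone with C8a as spiro carbon; O1 stabilises the cation the shift leaves, and the symmetric dienone has two identical migration termini.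
4. 9 ⇒ 7 by oxidative dearomatisation of a cheap syringyl phenol (ipso attack of the C2 hydroxyl); 7 ⇒ aryllithium 5 + Weinreb amide 4, with C2 coming from ethyl (S)-3-hydroxy-3-phenylpropanoate 3.
5. Ring order: both benzene rings are bought; the furanone ring (5) and then the pyranone ring (6) form in one flask in step 5; the diarylmethane link is made last.

Key step: step 5

Remark: the SMILES is read as the (2S)-flavanone; flavanone numbering (O1, C2, C3, C4, C4a, C5–C8, C8a) is used for every intermediate, also before the ring exists, and 1, 3 and 15 are taken as catalogue compounds.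

## Route

Step 1
Reactants: 1 4-bromo-2,6-dimethoxyphenol
Product: 2 (4-bromo-2,6-dimethoxyphenoxy)(tert-butyl)dimethylsilane
Conditions: TBSCl (1.2 equiv), imidazole (2.5 equiv), DMF, 25 °C
Reagents that add atoms: tert-butyldimethylsilyl chloride, CC(C)(C)[Si](C)(C)Cl
Why: Imidazole-promoted O-silylation masks the acidic phenol so that the bromine–lithium exchange of step 3 gives a clean aryllithium; a para silyloxy group cannot undergo retro-Brook migration and no stereocentre is involved.

Step 2
Reactants: 3 ethyl (3S)-3-hydroxy-3-phenylpropanoate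
Product: 4 (3S)-3-hydroxy-N-methoxy-N-methyl-3-phenylpropanamide
Conditions: MeNH(OMe)·HCl (1.5 equiv), i-PrMgCl (4.0 equiv), THF, −20 °C; aq NH4Cl
Reagents that add atoms: N,O-dimethylhydroxylamine hydrochloride, CNOC.Cl
Why: Weinreb amidation of the ester by the chloromagnesium amide of MeNH(OMe) should proceed at −20 °C on the magnesium alkoxide of the β-hydroxy ester without retro-aldol or dehydration, so the (S)-carbinol centre of 3, which becomes C2, is carried over unchanged.

Step 3
Reactants: 2 (4-bromo-2,6-dimethoxyphenoxy)(tert-butyl)dimethylsilane; 4 (3S)-3-hydroxy-N-methoxy-N-methyl-3-phenylpropanamide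
Product: 6 (3S)-1-[4-(tert-butyldimethylsilyloxy)-3,5-dimethoxyphenyl]-3-hydroxy-3-phenylpropan-1-one, via aryllithium 5 (not isolated)
Conditions: 2 (2.3 equiv), n-BuLi (2.2 equiv), THF, −78 °C; then 4 (1.0 equiv), −78 → −20 °C; aq NH4Cl
Reagents that add atoms: none
Why: Bromine–lithium exchange followed by Weinreb ketone synthesis: one equivalent of 5 removes the hydroxyl proton of 4 and the next adds once to the amide, the N,O-chelated tetrahedral adduct collapsing to the ketone only on quench, and no bond at the carbinol centre is touched.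

Step 4
Reactants: 6 (3S)-1-[4-(tert-butyldimethylsilyloxy)-3,5-dimethoxyphenyl]-3-hydroxy-3-phenylpropan-1-one
Product: 7 (3S)-3-hydroxy-1-(4-hydroxy-3,5-dimethoxyphenyl)-3-phenylpropan-1-one
Conditions: Bu4NF (1.1 equiv), AcOH (1.2 equiv), THF, 0 °C
Reagents that add atoms: none
Why: Fluoride cleavage of the aryl silyl ether, buffered with acetic acid so that the liberated phenoxide cannot trigger E1cB dehydration of the β-hydroxy ketone, leaves the stereocentre untouched.

Step 5
Reactants: 7 (3S)-3-hydroxy-1-(4-hydroxy-3,5-dimethoxyphenyl)-3-phenylpropan-1-one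
Product: 11 (2S)-6-hydroxy-5,7-dimethoxyflavanone, via aryloxy-λ3-iodane 8 (not isolated), via spirodienone 9 (not isolated), via oxocarbenium ion 10 (not isolated)
Conditions: PhI(OAc)2 (1.0 equiv), (CF3)2CHOH–CH2Cl2 (1:4), −20 °C, one flask; then CF3CO2H (5 equiv), −20 → 20 °C
Reagents that add atoms: none
Why: Proposed new method: ligand exchange of the phenol of 7 at iodine(III) gives aryloxyiodane 8, whose para carbon (C8a) is attacked by the tethered C2 hydroxyl with loss of PhI to give the 4-alkoxy-4-acylcyclohexa-2,5-dienone 9; CF3CO2H then protonates the dienone oxygen, the C4 acyl group shifts from C8a to the adjacent carbon (C4a) to leave the O1-stabilised oxocarbenium ion 10, and loss of the C4a proton rearomatises ring A. The closest known reaction types are the PhI(OAc)2 oxidative spiroetherification of 4-(3-hydroxyalkyl)phenols to 1-oxaspiro[4.5]deca-6,9-dien-8-ones and the acid-promoted dienone–phenol rearrangement, in which acyl groups migrate in preference to alkyl groups; new here is the carbonyl carbon at the ipso position, whose deactivating effect is offset by the two ortho methoxy groups. The five-membered ring is closed 5-exo-trig by O-attack on the ipso carbon; the six-membered pyranone is not closed but arises from it by the 1,2-acyl shift (a dissociative variant, acylium release and ortho re-acylation of the tethered aryl ether, would give the same product). No stereocentre is created: no bond at C2 is made or broken, so the (S) configuration of 3 is kept, and the spiro carbon of 9 is not stereogenic because the dienone ring is symmetric. The step needs ipso rather than ortho attack, secured by five-membered intramolecular delivery in a non-nucleophilic medium; acyl rather than oxygen migration, secured by the O1 lone pair, which stabilises the cation only if O1 stays on C8a; and one migration terminus, secured by the symmetry of the 2,6-dimethoxydienone. Adding the acid only after the oxidant is spent keeps the easily oxidised product phenol away from iodine(III).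

Step 6
Reactants: 11 (2S)-6-hydroxy-5,7-dimethoxyflavanone
Product: 12 (2S)-5,6,7-trimethoxyflavanone
Conditions: MeOH (3 equiv), PPh3 (1.5 equiv), DIAD (1.5 equiv), THF, 0 → 25 °C
Reagents that add atoms: methanol, CO
Why: Mitsunobu O-alkylation of the phenol with methanol is neutral and so avoids the base-induced retro-oxa-Michael ring opening through which a flavanone loses its C2 configuration.

Step 7
Reactants: 12 (2S)-5,6,7-trimethoxyflavanone
Product: 14 (2S)-5-hydroxy-6,7-dimethoxyflavanone, via boron chelate 13 (not isolated)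
Conditions: BCl3 (1.2 equiv), CH2Cl2, −78 → 0 °C; then H2O
Reagents that add atoms: none
Why: Chelation-controlled Lewis-acid demethylation: BCl3 binds the C4 carbonyl and should cleave only the peri 5-methoxy group by way of the six-membered chelate 13, which water hydrolyses, while the 6- and 7-methoxy groups and C2 are left untouched at low temperature.

Step 8
Reactants: 14 (2S)-5-hydroxy-6,7-dimethoxyflavanone; 15 2-(hydroxymethyl)-4-methoxyphenol
Product: 17 (2S)-5-hydroxy-8-[(2-hydroxy-5-methoxyphenyl)methyl]-6,7-dimethoxy-2-phenyl-2,3-dihydro-4H-chromen-4-one, via o-quinone methide 16 (not isolated)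
Conditions: ZnCl2 (1.5 equiv), 1,4-dioxane, 70 °C, slow addition of 15 (1.0 equiv) to 14 (1.5 equiv)
Reagents that add atoms: none
Why: Friedel–Crafts ortho-hydroxybenzylation: ZnCl2 dehydrates 15 to the o-quinone methide 16, which is attacked by C8 of 14, the only unsubstituted A-ring carbon and para to the 5-hydroxyl, so that regiochemistry is not in question and no bond at C2 is involved.

## Compound list

1 | 4-bromo-2,6-dimethoxyphenol | COc1cc(Br)cc(OC)c1O | starting material
2 | (4-bromo-2,6-dimethoxyphenoxy)(tert-butyl)dimethylsilane | COc1cc(Br)cc(OC)c1O[Si](C)(C)C(C)(C)C | intermediate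
3 | ethyl (3S)-3-hydroxy-3-phenylpropanoate | CCOC(=O)C[C@H](O)c1ccccc1 | starting material
4 | (3S)-3-hydroxy-N-methoxy-N-methyl-3-phenylpropanamide | CON(C)C(=O)C[C@H](O)c1ccccc1 | intermediate
5 | [4-(tert-butyldimethylsilyloxy)-3,5-dimethoxyphenyl]lithium | [Li]c1cc(OC)c(O[Si](C)(C)C(C)(C)C)c(OC)c1 | intermediate (not isolated)
6 | (3S)-1-[4-(tert-butyldimethylsilyloxy)-3,5-dimethoxyphenyl]-3-hydroxy-3-phenylpropan-1-one | COc1cc(cc(OC)c1O[Si](C)(C)C(C)(C)C)C(=O)C[C@H](O)c1ccccc1 | intermediate
7 | (3S)-3-hydroxy-1-(4-hydroxy-3,5-dimethoxyphenyl)-3-phenylpropan-1-one | COc1cc(cc(OC)c1O)C(=O)C[C@H](O)c1ccccc1 | intermediate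
8 | (3S)-1-{4-[acetoxy(phenyl)-λ3-iodanyloxy]-3,5-dimethoxyphenyl}-3-hydroxy-3-phenylpropan-1-one | CC(=O)OI(c1ccccc1)Oc1c(OC)cc(cc1OC)C(=O)C[C@H](O)c1ccccc1 | intermediate (not isolated)
9 | (2S)-7,9-dimethoxy-2-phenyl-1-oxaspiro[4.5]deca-6,9-diene-4,8-dione | O=C1C[C@@H](c2ccccc2)OC13C=C(OC)C(=O)C(OC)=C3 | intermediate (not isolated)
10 | (2S)-6-hydroxy-5,7-dimethoxy-4-oxo-2-phenyl-3,4-dihydro-2H,4aH-chromen-1-ium trifluoroacetate (cation after the acyl shift) | O=C1C[C@@H](c2ccccc2)[O+]=C2C=C(OC)C(O)=C(OC)C12.[O-]C(=O)C(F)(F)F | intermediate (not isolated)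
11 | (2S)-6-hydroxy-5,7-dimethoxyflavanone | COc1cc2O[C@H](c3ccccc3)CC(=O)c2c(OC)c1O | intermediate
12 | (2S)-5,6,7-trimethoxyflavanone | COc1cc2O[C@H](c3ccccc3)CC(=O)c2c(OC)c1OC | intermediate
13 | (2S)-5-(dichloroboranyloxy)-6,7-dimethoxyflavanone (boron chelate of 14) | COc1cc2O[C@H](c3ccccc3)CC(=O)c2c(OB(Cl)Cl)c1OC | intermediate (not isolated)
14 | (2S)-5-hydroxy-6,7-dimethoxyflavanone | COc1cc2O[C@H](c3ccccc3)CC(=O)c2c(O)c1OC | intermediate
15 | 2-(hydroxymethyl)-4-methoxyphenol | COc1ccc(O)c(CO)c1 | starting material
16 | 4-methoxy-6-methylidenecyclohexa-2,4-dien-1-one | C=C1C=C(OC)C=CC1=O | intermediate (not isolated)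
17 | (2S)-5-hydroxy-8-[(2-hydroxy-5-methoxyphenyl)methyl]-6,7-dimethoxy-2-phenyl-2,3-dihydro-4H-chromen-4-one | COc1ccc(O)c(Cc2c(OC)c(OC)c(O)c3c2O[C@H](c2ccccc2)CC3=O)c1 | target

## Step count and risks

Total steps: 8. Longest linear sequence: 7 steps (1 → 2 → 6 → 7 → 11 → 12 → 14 → 17).

Steps most likely to fail:

Step 5 (Proposed new method). What may go wrong: instead of ipso attack by the tethered hydroxyl, external nucleophiles add at the methoxy-bearing ortho carbons (oxidative demethylation towards an o-quinone), or the acyl side chain is expelled after ipso attack. The fallback uses known chemistry, sets out from 7 and takes the carbonyl out of conjugation before the dearomatisation. NaBH4 (MeOH, 0 °C) should give (3S)-1-(4-hydroxy-3,5-dimethoxyphenyl)-3-phenylpropane-1,3-diol F1 as a mixture of C1 epimers that converge later. PhI(OAc)2 (MeCN, NaHCO3, 0 °C), now the established spiroetherification of a 4-alkylphenol, should give (2S)-4-hydroxy-7,9-dimethoxy-2-phenyl-1-oxaspiro[4.5]deca-6,9-dien-8-one F2. Dess–Martin periodinane (CH2Cl2, NaHCO3, 25 °C) oxidises the secondary alcohol and comes back to the route at 9, which is then isolated and rearranged with CF3CO2H as in the second stage of step 5.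

Step 8. What may go wrong: oligomerisation of the quinone methide, further benzylation of the newly introduced phenol ring, or Lewis-acid-assisted ring opening of the flavanone with loss of configuration. The fallback makes the C8–CH2 bond by cross-coupling and sets out from 12 and 15. NIS with catalytic CF3CO2H (MeCN, 25 °C) should give (2S)-8-iodo-5,6,7-trimethoxyflavanone F3. Compound 15 is O-benzylated at the phenol (BnBr, K2CO3, acetone) to [2-(benzyloxy)-5-methoxyphenyl]methanol F4, converted with conc. HCl into 1-(benzyloxy)-2-(chloromethyl)-4-methoxybenzene F5, and with zinc dust and LiCl (THF) into {[2-(benzyloxy)-5-methoxyphenyl]methyl}zinc chloride F6. Negishi coupling of F3 with F6 (Pd(OAc)2, SPhos, THF, 25 °C) should give (2S)-8-{[2-(benzyloxy)-5-methoxyphenyl]methyl}-5,6,7-trimethoxyflavanone F7. BCl3 with pentamethylbenzene (CH2Cl2, −78 to −20 °C) then removes the benzyl ether and the chelated 5-methyl ether together and comes back to the route at the target 17.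

Step 7. What may go wrong: cleavage of the 6-methoxy group next to the boron chelate as well (over-demethylation). The fallback changes the order of events so that this cleavage becomes harmless, and sets out from 11, where O6 is still free. BCl3 (CH2Cl2, −78 to 0 °C) cleaves the chelated 5-methyl ether to give (2S)-5,6-dihydroxy-7-methoxyflavanone F8. Mitsunobu methylation with one equivalent of methanol (PPh3, DIAD, THF) then takes the non-chelated, more acidic 6-hydroxyl and comes back to the route at 14.

## Further compounds

F1 | step 5 | (3S)-1-(4-hydroxy-3,5-dimethoxyphenyl)-3-phenylpropane-1,3-diol (C1 epimers) | COc1cc(cc(OC)c1O)C(O)C[C@H](O)c1ccccc1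
F2 | step 5 | (2S)-4-hydroxy-7,9-dimethoxy-2-phenyl-1-oxaspiro[4.5]deca-6,9-dien-8-one (C4 epimers) | OC1C[C@@H](c2ccccc2)OC13C=C(OC)C(=O)C(OC)=C3
F3 | step 8 | (2S)-8-iodo-5,6,7-trimethoxyflavanone | COc1c(I)c2O[C@H](c3ccccc3)CC(=O)c2c(OC)c1OC
F4 | step 8 | [2-(benzyloxy)-5-methoxyphenyl]methanol | COc1ccc(OCc2ccccc2)c(CO)c1
F5 | step 8 | 1-(benzyloxy)-2-(chloromethyl)-4-methoxybenzene | COc1ccc(OCc2ccccc2)c(CCl)c1
F6 | step 8 | {[2-(benzyloxy)-5-methoxyphenyl]methyl}zinc chloride | COc1ccc(OCc2ccccc2)c(C[Zn]Cl)c1
F7 | step 8 | (2S)-8-{[2-(benzyloxy)-5-methoxyphenyl]methyl}-5,6,7-trimethoxyflavanone | COc1ccc(OCc2ccccc2)c(Cc2c(OC)c(OC)c(OC)c3c2O[C@H](c2ccccc2)CC3=O)c1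
F8 | step 7 | (2S)-5,6-dihydroxy-7-methoxyflavanone | COc1cc2O[C@H](c3ccccc3)CC(=O)c2c(O)c1O
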